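1. The teal run carries more starting material than the blue run on the same reagent charge, so the two runs together show what the starting material does to the pace; neither varies the reagent.

| flask | starting material | reagent in the second phase | remark | time | volume of the second phase over the first |
|---|---|---|---|---|---|
| blue | 20 mM | 14 mM | the very flask that is asked about, followed so far |  |  |
| teal | 30 mM | 14 mM | run made earlier |  |  |
| flask | 20 mM | 14.0 mM |  | 20 h | 0.50 |

| run | time / h | target / % |
|---|---|---|
| blue | 2.00 | 6.6 |
| blue | 4.00 | 11.2 |
| blue | 6.00 | 14.1 |
| blue | 8.00 | 17.9 |
| teal | 4.00 | 11.1 |
| teal | 8.00 | 16.1 |
| teal | 10.0 | 18.3 |
| teal | 15.0 | 23.0 |

(readings scatter by 1 percentage point)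

- in the second phase: reagent in the second phase; everything else is in the first
- charges count per volume of the first phase; a concentration in a rate is the amount of a species over the volume of its own phase; every rate counts per litre of the first phase
- on the list of suspects stand: starting material + reagent in the reaction phase -> target; reagent in the reaction phase <-> reagent in the second phase; reagent in the reaction phase <-> dormant form; target <-> isomer of the product
- the earlier runs hold the two phases in the same ratio of volumes as the flask asked about

- Saturday's: doubling the transfer coefficient of the reagent in the second phase, all else as stated
- Tuesday's: doubling the amount of reagent in the second phase, all else as stated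

- the target standing at 20 h, as a percentage of the starting material charged
- the change that raises the amount of target at 20 h, in percent of the starting material charged most ("none" if none brings more than 2 percentage points) (Saturday's / Tuesday's / none)
- amount of target at 20 h, in percent of the starting material charged, after Tuesday's

2. Among the suspects, the step starting material + reagent in the reaction phase -> target takes one of each. Dividing the rate at which that step spends reagent by the rate at which it spends starting material gives one, and time drops out: each mM of target costs one mM of each charge. Reagent is therefore the limiting reagent in the flask, and its charge sets a ceiling of 70.0 % of the starting material; the teal ceiling is 46.7 %.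

3. This reckoning, which is not the forecast's, assumes that the reagent in the reaction phase stays a fixed share of the unspent reagent. Let f_A be the share of starting material left, f_R the share of reagent unspent, c_A and c_R their charges, and t the time. Then ln(f_A/f_R)/((c_A − c_R)t) is constant. The last teal reading gives 1.74 L mol⁻¹ h⁻¹. This is the pace constant κ, the target made per hour for each unit of starting material and unspent reagent.

4. There are two ways to the flask's number. The last blue reading gives κ = 2.04 L mol⁻¹ h⁻¹ and so 33.7 %, while the teal value gives 30.5 %. They part, and the blue way cheats: it was read early, and the teal κ, as read through the scatter, sinks from 1.93 L mol⁻¹ h⁻¹ at 8.00 h to the later value. The reckoning therefore commits to 30.5 %.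

5. For Tuesday's, the same κ gives 52.9 %, with starting material now the limiting charge. For Saturday's, the blue pace over the first 2.00 h exceeds its latest pace. The readings show no lag, so faster transfer promises little.

6. The forecast gives 28 % (24.5 % to 32 %), names Tuesday's as best, and gives 44 % after it (34 % to 53 %), on the ground that “Doubling the reagent roughly doubles the drive”. Its Tuesday figure stands below this reckoning's.

7. The flask gives 30.1 %, the best change is Tuesday's, and after it the target stands at 51.2 %. Saturday's adds 0.13 percentage points and Tuesday's adds 21 points. Read backwards from the flask's own number, κ is 1.70 L mol⁻¹ h⁻¹, against 1.74 L mol⁻¹ h⁻¹ from the teal run.

    starting material + reagent in the reaction phase → target (k = 6.00 L mol⁻¹ h⁻¹)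
    reagent in the reaction phase ⇌ reagent in the second phase, rate k2*([reagent in the reaction phase] - [reagent in the second phase]/K2) per volume of the first phase (partition coefficient = 2.90, kL = 3.70 h⁻¹)
    reagent in the reaction phase ⇌ dormant form (K = 2.20, k = 0.0250 h⁻¹)
    target ⇌ isomer of the product (K = 0.360, k = 0.0160 h⁻¹)

8. The same flask read at 5.0 h falls earlier than the last blue reading, within the span of the blue run, so the blue κ is used and gives 12.2 %. The computed value is 12.9 %.

(The earlier runs and the new flask are calculated with constants of no real substance; noise was put on by code.)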